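(The runs stem from a simulated flask for an exercise.)

Slowness is the danger in this flask: if the racemization catalyst swaps the two substrates too slowly, the faster-reacting left-handed substrate thins out and the excess in the product falls. The flask carries less racemization catalyst than either earlier run.

| flask | left-handed substrate | right-handed substrate | reagent | racemization catalyst | remark | time |
|---|---|---|---|---|---|---|
| Monday's | 0.25 M | 0.25 M | 0.625 M | 2.1 mM | run made earlier |  |
| Thursday's | 0.25 M | 0.25 M | 0.625 M | 3.3 mM | run made earlier |  |
| flask | 0.25 M | 0.25 M | 0.625 M | 1.5 mM |  | 2.0 h |

| run | time / min | left-handed product / % | right-handed product / % | left-handed substrate / % |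
|---|---|---|---|---|
| Monday's | 20.0 | 25.4 | 15.7 | 28.9 |
| Monday's | 40.0 | 36.4 | 23.2 | 19.1 |
| Monday's | 60.0 | 44.4 | 28.1 | 14.4 |
| Monday's | 80.0 | 47.7 | 30.4 | 10.5 |
| Monday's | 90.0 | 48.4 | 31.1 | 9.8 |
| Monday's | 120 | 52.5 | 34.9 | 6.4 |
| Thursday's | 20.0 | 25.4 | 16.5 | 28.2 |
| Thursday's | 40.0 | 36.5 | 23.9 | 19.4 |
| Thursday's | 60.0 | 43.3 | 28.6 | 14.8 |
| Thursday's | 80.0 | 47.6 | 29.5 | 11.5 |
| Thursday's | 90.0 | 49.5 | 31.2 | 8.8 |
| Thursday's | 120 | 52.3 | 33.6 | 7.1 |

(scatter of a reading: 0.5 percentage points)

- reagent is single-handed; left-handed substrate and right-handed substrate are mirror images of each other, charged as a racemate, each of them at the stated concentration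
- an excess is the difference of the two amounts in percent of their sum
- an excess is below zero if the other one leads
- the handed part of reagent does not stay in what it makes, so the products of the two hands are mirror images too

- left-handed product and right-handed product together, in percent of the left-handed substrate and right-handed substrate charged together, at 2.0 h
- excess of left-handed product over right-handed product in the product at 2.0 h
- whether the exchange between left-handed substrate and right-handed substrate keeps pace with the reaction: how far the product's excess at 2.0 h gets from its value without exchange to its value with instant exchange (above 80% keeps pace, below 20% hardly takes part, else lags behind)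

I start from the two runs. Summed over the samples of each run, the product excess reads 21.9% on Monday and 21.8% on Thursday. I take their mean, 21.9%, as the instant-exchange excess. That makes the selectivity factor, the ratio of the two product peaks while the substrates stay equal, 1.56.

The last samples of the two runs put the total near 86.7%, and I take that reading for this flask.

How low could the excess go? Without exchange, the left-handed fraction remaining is the right-handed fraction raised to that factor. With 20.0% of the right-handed substrate left, 14.1% of the substrate remains, close to the 13.3% required. The excess is then 6.91%, so keeping pace needs 18.9%.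

Is the lag that large? I take a small lag as inverse to catalyst and grant the two runs a difference of one reading's scatter. My estimate of the lag in this flask is then 1.9 percentage points, leaving 20.0%, above that mark. So I expect the exchange to keep pace.

The forecast gives 86% of product, an excess of 21.2% where I reckon 20.0%, and keeps pace: “so exchange is already fast”.

The flask gives 85.9%, 22.1% and keeps pace, 99.1% of the way.

    reagent + left-handed substrate → left-handed product (k = 0.00110 M⁻¹ s⁻¹)
    reagent + right-handed substrate → right-handed product (k = 7.00 × 10⁻⁴ M⁻¹ s⁻¹)
    left-handed substrate + racemization catalyst ⇌ right-handed substrate + racemization catalyst, rate k3*[racemization catalyst]*[left-handed substrate] forward; the back reaction follows from the equilibrium constant (k = 56.0 M⁻¹ s⁻¹)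
    racemization catalyst → spent catalyst (k = 5.10 × 10⁻⁴ s⁻¹)
    reagent → decomposition product (k = 3.00 × 10⁻⁶ s⁻¹)

At 2.00 h the flask holds 6.99% left-handed and 7.11% right-handed substrate, with racemization catalyst at 2.54% of its charge. The factor 1.56 splits 85.9% into 33.6% right-handed product; the flask holds 33.5%.

In the neighbouring flask with 1.1 M of reagent, the factor gives an excess of 21.9% and, from 98.8% of product, 38.6% right-handed product. Computed, that flask gives 22.0% and 38.5%.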